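The constants of these flasks are not given, so what they do has to be read from the earlier runs of this kinetic resolution.

the same everywhere: left-handed substrate 0.21 M; right-handed substrate 0.21 M; free catalyst 10 mol%; racemization catalyst 0.5 mol%; impurity 0.93 mM
- grey: partner 3 equiv; the very flask that is asked about, followed so far
- blue: partner 4.5 equiv; run made earlier
- flask: partner 3.00 equiv; time 1.5 h

| run | time / min | left-handed substrate / % | right-handed substrate / % |
|---|---|---|---|
| grey | 2.00 | 36 | 48 |
| grey | 5.00 | 23 | 44 |
| grey | 12.0 | 12 | 40 |
| grey | 25.0 | 11 | 36 |
| blue | 8.00 | 13 | 38 |
| blue | 15.0 | 6 | 29 |
| blue | 40.0 | 4 | 24 |
| blue | 90.0 | 5 | 22 |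

(scatter of a reading: 1.5 percentage points)

- free catalyst is single-handed; left-handed substrate and right-handed substrate are mirror images of each other, charged as a racemate, each of them at the stated concentration
- an excess is below zero if the other one leads

- part of the left-handed substrate and right-handed substrate charged together that has reacted at 1.5 h
- excess of left-handed product over right-handed product in the product at 1.5 h
- excess of right-handed substrate over left-handed substrate among what is left of the two at 1.5 h

The first setting is partner. By hand, more partner should carry the reaction further, and it does: blue, at 4.5 equiv, has 72.0% reacted at 40.0 min, while grey, at 3 equiv, has 53.0% at 25.0 min. Yet the two substrates together in blue read 28.0% at 40.0 min and 27.0% at 90.0 min, against a scatter of 1.5 percentage points.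

The second setting is time. By hand, a later reading adds little product once that sum stands still. Mirror-image substrates still head for equal amounts, so [right-handed substrate] − [left-handed substrate] should shrink. In blue it reads 20 points, then 17 points. That gives a reading of 3.55 h for the racemization half-life, the time in which this difference halves after the product steps stop. It is rough, given the scatter.

Carried from grey's last reading to 1.5 h, the difference becomes 20.2%. Over the remainder the forecast expects, this reckoning gives an eS of 47.0%, which differs from the forecast's own figure.

The forecast gives 57% reacted, an eP of 55% and an eS of 53%, and it sees “weak racemization, roughly 0.004 per min”.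

The flask gives 59.3% reacted, an eP of 48.0% and an eS of 42.3%. Its substrate difference stands at 17 points, below the reckoned 20.2%.

    partner → decomposed reagent (k = 0.00100 s⁻¹)
    left-handed substrate + racemization catalyst ⇌ right-handed substrate + racemization catalyst, rate k2*[racemization catalyst]*[left-handed substrate] forward; the back reaction follows from the equilibrium constant (k = 0.410 L mol⁻¹ s⁻¹)
    2 partner → self-condensation product (k = 3.50 × 10⁻⁵ L mol⁻¹ s⁻¹)
    racemization catalyst + impurity → spent catalyst (k = 75.0 L mol⁻¹ s⁻¹)
    partner + free catalyst + left-handed substrate → free catalyst + left-handed product (k = 0.250 L² mol⁻² s⁻¹)
    partner + free catalyst + right-handed substrate → free catalyst + right-handed product (k = 0.0480 L² mol⁻² s⁻¹)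

At 1.50 h, with partner at 0.047% of its charge, left-handed substrate goes to left-handed product at 0.032 of the rate of its forward step to right-handed substrate. At 15.0 h, this flask holds left-handed substrate at 20.3% and right-handed substrate at 20.4%. In a flask with 0.750 equiv of partner, the product lead stands at 13 points; taken as a substrate difference and decayed with 3.55 h over the whole 1.5 h, it reckons to 9.40%, and that flask shows less than this, a substrate difference of 7.7 points.

The runs come from a simulation for substances that don't exist.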